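Ring C is cut through C1–C2 and C4–C5. Its three contiguous oxygens (C1, C6, C5) and the hydrogens on C2 and C4 are the imprint of a ketone carbonyl (C6) flanked by two aryloxymethylene carbons. C2–C3–C4 is a malonaldehyde whose nitro group serves as a masked C3 hydroxyl. One double aldol condensation therefore forges both C–C bonds, closes and aromatises ring C, and leaves the C6 phenol free for ring E. The precursor is the symmetric 1,3-bis(biaryloxy)propan-2-one. Its two crowded ring B–O–ring C ethers arise by plain SN2 displacement on 1,3-dichloroacetone with the permethylated ring A–B phenol.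

Key step: step 4

Remarks on the chemistry
- Labels: ring A is the terminal 2,4,6-trioxygenated ring and ring B is the ring joined to it and to ring C through oxygen. Ring C is the central ring, with C1 and C5 bearing O–ring B, C6 bearing O–ring E, C3 bearing OH, and C2 and C4 bearing H. Ring E is the 3,4,5-trioxygenated ring. ArO stands for (2,2',4,4',6,6'-hexamethoxybiphenyl-3-yl)oxy.
- Each biaryl axis carries a ring A that is symmetric about the axis, so the target has no stereogenic element and no step has to control configuration.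
- Assumption: sodium nitromalonaldehyde monohydrate is purchased. It is shock- and heat-sensitive, so it is kept as the hydrate and used in solution behind a shield.

Step 1
Reactants: 1 2-iodo-1,3,5-trimethoxybenzene (2 equiv)
Product: 2 2,2',4,4',6,6'-hexamethoxybiphenyl
Conditions: activated Cu bronze (4 equiv), neat melt, 230 °C, Ar
Reagents that add atoms: none
Why: This is a classical Ullmann homocoupling, which tolerates electron-rich, di-ortho-substituted aryl iodides, and the symmetric coupling avoids the hindered cross-coupling that a tetra-ortho-oxygenated biaryl would otherwise require.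

Step 2
Reactants: 2 2,2',4,4',6,6'-hexamethoxybiphenyl
Product: 5 2,2',4,4',6,6'-hexamethoxybiphenyl-3-ol (ArOH), via aryllithium 3 (not isolated), via dimethyl arylboronate 4 (not isolated)
Conditions: n-BuLi (0.85 equiv), THF, 0 °C → rt; B(OMe)3, −78 °C → rt; AcOH, 30% H2O2, 0 °C → rt; Na2SO3 quench
Reagents that add atoms: hydrogen peroxide, OO (new oxygen of 5); n-butyllithium, [Li]CCCC (lithium of 3); trimethyl borate, COB(OC)OC (boron and methoxy groups of 4)
Why: Directed ortho-metalation, borylation and peroxide oxidation have only one possible site because all four ring hydrogens of 2 are equivalent and each lies between two methoxy groups; a deficit of n-BuLi keeps dilithiation low, neutral unreacted 2 is recovered when 5 is extracted into base, and placing the oxygen after the biaryl bond means no oxidation-prone free phenol ever meets a halogenating agent.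

Step 3
Reactants: 5 2,2',4,4',6,6'-hexamethoxybiphenyl-3-ol (2.05 equiv); 6 1,3-dichloroacetone
Product: 8 1,3-bis(ArO)propan-2-one, via monochloro ketone 7 (not isolated)
Conditions: K2CO3 (2.5 equiv), KI (0.2 equiv), MeCN, 50 °C, Ar
Reagents that add atoms: none
Why: The twofold Williamson-type SN2 displacement at carbonyl-activated primary chlorides (iodide catalysis) should outrun enolisation by the weak base, so both hindered ring B–O–C bonds are made at unhindered sp3 carbon.

Step 4
Reactants: 8 1,3-bis(ArO)propan-2-one; 9 sodium nitromalonaldehyde monohydrate (1.5 equiv)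
Product: 11 2,6-bis(ArO)-4-nitrophenol, via open-chain nitro enal 10 (not isolated)
Conditions: NaOH (1.2 equiv, 1 M aq.), EtOH–THF–H2O (homogeneous), 0 °C → rt, 48–72 h; then 1 M HCl to pH 3
Reagents that add atoms: none
Why: Hydroxide enolises one OCH2 group of 8, the enolate adds to a formyl carbon of 9 and water is lost to give 10 (bond C1–C2); the second OCH2 group then enolises and attacks the remaining formyl carbon (bond C5–C4), and dehydration plus tautomerisation of the resulting 4-nitrocyclohexadienone ends irreversibly at the aromatic nitrophenolate. The closest known reaction type is this same double aldol benzannulation of ketones bearing two alpha-methylene groups (diethyl ketone, dibenzyl ketone, acetonedicarboxylates) with sodium nitromalonaldehyde to give 2,6-disubstituted 4-nitrophenols, so 8 is a new member of a proven substrate class. Ring C closes in the 6-(enolendo)-exo-trig mode, since the enolate bond C5=C6 lies inside and the formyl C=O outside the forming ring, and the C1=C2 geometry of 10 equilibrates through its delocalised anion, so the E form that can cyclise is always replenished. No stereocentre is created. Regiochemistry cannot arise because ketone and dialdehyde are both symmetric; chemoselectivity is secured by the substrate, whose oxygen-acidified OCH2 groups are its only acidic C–H bonds, whose electron-rich aryloxides are too poor as leaving groups for elimination or Favorskii-type loss, and whose two ethers end up meta to the nitro group and hence inert to hydroxide. A homogeneous medium, a modest excess of 9 and little free hydroxide hold back the two competitors, self-aldolisation of 8 and hydrolytic deformylation of 9.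

Step 5
Reactants: 12 5-iodo-1,2,3-trimethoxybenzene; 13 1,3,5-trimethoxybenzene
Product: 15 (3,4,5-trimethoxyphenyl)(2,4,6-trimethoxyphenyl)iodonium tosylate, via hydroxy(tosyloxy)iodoarene 14 (not isolated)
Conditions: mCPBA (1.05 equiv), TsOH·H2O (1.05 equiv), MeCN, 60–77 °C, 30 min; then 13 (1.05 equiv), 10 min; Et2O trituration
Reagents that add atoms: p-toluenesulfonic acid, Cc1ccc(cc1)S(=O)(=O)O (tosylate of 14 and 15); mCPBA, O=C(OO)c1cccc(Cl)c1 (hydroxyl oxygen of 14)
Why: The aryl iodide is oxidised in one pot to the trivalent-iodine species, which then undergoes electrophilic aromatic substitution on 13, the standard entry to aryl(2,4,6-trimethoxyphenyl)iodonium salts; the iodine position fixes the ring E substitution pattern and the trimethoxyphenyl group acts as a non-transferable ligand.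

Step 6
Reactants: 11 2,6-bis(ArO)-4-nitrophenol; 15 (3,4,5-trimethoxyphenyl)(2,4,6-trimethoxyphenyl)iodonium tosylate (1.3 equiv)
Product: 16 1,3-bis(ArO)-5-nitro-2-(3,4,5-trimethoxyphenoxy)benzene
Conditions: K2CO3 (1.5 equiv), MeCN, 70 °C
Reagents that add atoms: none
Why: Metal-free O-arylation of a phenoxide with a diaryliodonium salt (ligand exchange at trivalent iodine, then ligand coupling) tolerates 2,6-disubstituted and nitro-substituted phenols; the far more electron-rich 2,4,6-trimethoxyphenyl ligand stays on iodine so only the ortho-unsubstituted ring E is transferred, and the weak base excludes an aryne pathway that would scramble ring E.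

Step 7
Reactants: 16 1,3-bis(ArO)-5-nitro-2-(3,4,5-trimethoxyphenoxy)benzene
Product: 17 3,5-bis(ArO)-4-(3,4,5-trimethoxyphenoxy)aniline
Conditions: H2 (1 atm), 10% Pd/C, EtOAc–EtOH, rt
Reagents that add atoms: none
Why: This is catalytic hydrogenation of an aromatic nitro group, to which aryl methyl ethers, diaryl ethers and the biaryl bonds are inert.

Step 8
Reactants: 17 3,5-bis(ArO)-4-(3,4,5-trimethoxyphenoxy)aniline
Product: 19 3,5-bis(ArO)-4-(3,4,5-trimethoxyphenoxy)phenol, via diazonium tetrafluoroborate 18 (not isolated)
Conditions: HBF4 (48% aq., 2 equiv), t-BuONO (1.05 equiv, slow addition), MeCN, 0 °C; then Cu(NO3)2·3H2O (large excess), Cu2O (cat.), H2O, rt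
Reagents that add atoms: tert-butyl nitrite, CC(C)(C)ON=O (second nitrogen of 18); tetrafluoroboric acid, [H+].F[B-](F)(F)F (counter-ion of 18); water, O (oxygen of 19)
Why: Diazotisation in organic medium is followed by Sandmeyer-type hydroxy-dediazoniation, in which monovalent copper reduces the diazonium ion to the aryl radical and aquated divalent copper delivers OH at rt; this is the usual way to convert a nitro-derived amine on a diaryl ether into a phenol, and one equivalent of nitrite added to the ammonium salt favours N- over C-nitrosation while the low temperature suppresses azo coupling with the methoxyarene rings.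

Step 9
Reactants: 19 3,5-bis(ArO)-4-(3,4,5-trimethoxyphenoxy)phenol
Product: 20 target CNP0279880.0
Conditions: BBr3 (30 equiv), CH2Cl2, −78 °C → rt → 40 °C, Ar; ice-water quench; EtOAc extraction; Sephadex LH-20, degassed solvents
Reagents that add atoms: none
Why: In this Lewis-acid ether cleavage BBr3 binds each methoxy oxygen and bromide removes the methyl group by SN2, whereas diaryl ether and biaryl bonds offer no sp3 carbon to attack; the aqueous rather than methanolic quench avoids acid-catalysed re-etherification of the phloroglucinol-type rings.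

Compound list
1 | 2-iodo-1,3,5-trimethoxybenzene | COc1cc(OC)c(I)c(OC)c1 | starting material
2 | 2,2',4,4',6,6'-hexamethoxybiphenyl | COc1cc(OC)c(-c2c(OC)cc(OC)cc2OC)c(OC)c1 | intermediate
3 | 3-lithio-2,2',4,4',6,6'-hexamethoxybiphenyl | [Li]c1c(OC)cc(OC)c(-c2c(OC)cc(OC)cc2OC)c1OC | intermediate
4 | dimethyl (2,2',4,4',6,6'-hexamethoxybiphenyl-3-yl)boronate | COB(OC)c1c(OC)cc(OC)c(-c2c(OC)cc(OC)cc2OC)c1OC | intermediate
5 | 2,2',4,4',6,6'-hexamethoxybiphenyl-3-ol (ring A–B phenol, ArOH) | Oc1c(OC)cc(OC)c(-c2c(OC)cc(OC)cc2OC)c1OC | intermediate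
6 | 1,3-dichloroacetone | O=C(CCl)CCl | starting material
7 | 1-chloro-3-(ArO)propan-2-one | O=C(CCl)COc1c(OC)cc(OC)c(-c2c(OC)cc(OC)cc2OC)c1OC | intermediate
8 | 1,3-bis(ArO)propan-2-one | O=C(COc1c(OC)cc(OC)c(-c2c(OC)cc(OC)cc2OC)c1OC)COc1c(OC)cc(OC)c(-c2c(OC)cc(OC)cc2OC)c1OC | intermediate
9 | sodium nitromalonaldehyde (sold as monohydrate; salt of O=CC(C=O)[N+](=O)[O-]) | [Na+].O=C[C-](C=O)[N+](=O)[O-] | starting material
10 | (E)-4,6-bis(ArO)-2-nitro-5-oxohex-3-enal (neutral form; C2 of the chain is acidic and configurationally labile) | O=CC([N+](=O)[O-])/C=C(Oc1c(OC)cc(OC)c(-c2c(OC)cc(OC)cc2OC)c1OC)\C(=O)COc1c(OC)cc(OC)c(-c2c(OC)cc(OC)cc2OC)c1OC | intermediate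
11 | 2,6-bis(ArO)-4-nitrophenol | O=[N+]([O-])c1cc(Oc2c(OC)cc(OC)c(-c3c(OC)cc(OC)cc3OC)c2OC)c(O)c(Oc2c(OC)cc(OC)c(-c3c(OC)cc(OC)cc3OC)c2OC)c1 | intermediate
12 | 5-iodo-1,2,3-trimethoxybenzene | COc1cc(I)cc(OC)c1OC | starting material
13 | 1,3,5-trimethoxybenzene | COc1cc(OC)cc(OC)c1 | starting material
14 | [hydroxy(tosyloxy)iodo]-3,4,5-trimethoxybenzene | COc1cc(I(O)OS(=O)(=O)c2ccc(C)cc2)cc(OC)c1OC | intermediate
15 | (3,4,5-trimethoxyphenyl)(2,4,6-trimethoxyphenyl)iodonium tosylate | COc1cc(OC)c([I+]c2cc(OC)c(OC)c(OC)c2)c(OC)c1.Cc1ccc(cc1)S(=O)(=O)[O-] | intermediate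
16 | 1,3-bis(ArO)-5-nitro-2-(3,4,5-trimethoxyphenoxy)benzene | O=[N+]([O-])c1cc(Oc2c(OC)cc(OC)c(-c3c(OC)cc(OC)cc3OC)c2OC)c(Oc2cc(OC)c(OC)c(OC)c2)c(Oc2c(OC)cc(OC)c(-c3c(OC)cc(OC)cc3OC)c2OC)c1 | intermediate
17 | 3,5-bis(ArO)-4-(3,4,5-trimethoxyphenoxy)aniline | Nc1cc(Oc2c(OC)cc(OC)c(-c3c(OC)cc(OC)cc3OC)c2OC)c(Oc2cc(OC)c(OC)c(OC)c2)c(Oc2c(OC)cc(OC)c(-c3c(OC)cc(OC)cc3OC)c2OC)c1 | intermediate
18 | 3,5-bis(ArO)-4-(3,4,5-trimethoxyphenoxy)benzenediazonium tetrafluoroborate | N#[N+]c1cc(Oc2c(OC)cc(OC)c(-c3c(OC)cc(OC)cc3OC)c2OC)c(Oc2cc(OC)c(OC)c(OC)c2)c(Oc2c(OC)cc(OC)c(-c3c(OC)cc(OC)cc3OC)c2OC)c1.F[B-](F)(F)F | intermediate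
19 | 3,5-bis(ArO)-4-(3,4,5-trimethoxyphenoxy)phenol (pentadecamethyl ether of the target) | Oc1cc(Oc2c(OC)cc(OC)c(-c3c(OC)cc(OC)cc3OC)c2OC)c(Oc2cc(OC)c(OC)c(OC)c2)c(Oc2c(OC)cc(OC)c(-c3c(OC)cc(OC)cc3OC)c2OC)c1 | intermediate
20 | CNP0279880.0 (sixteen free hydroxyls, no stereogenic element) | Oc1cc(O)c(-c2c(O)cc(O)c(Oc3cc(O)cc(Oc4c(O)cc(O)c(-c5c(O)cc(O)cc5O)c4O)c3Oc3cc(O)c(O)c(O)c3)c2O)c(O)c1 | target

Total step count: 9
Longest linear sequence: 8 (steps 1, 2, 3, 4, 6, 7, 8, 9)

Steps most likely to fail

1. Step 4. The ketone enolate may add too slowly to the anionic, weakly electrophilic dialdehyde. Self-aldolisation of the electrophilic ketone and hydroxide-induced deformylation of the dialdehyde would then consume both partners, and separation of the lipophilic ketone from the aqueous phase would make this worse.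
 - The fallback sets out from 8 and builds ring C in a [5+1] sense instead.
 - Heating 8 with N,N-dimethylformamide dimethyl acetal (neat or in toluene, 110 °C) uses a neutral and much stronger electrophile. It should aminomethylenate both OCH2 groups to give (1Z,4Z)-1,5-bis(dimethylamino)-2,4-bis(ArO)penta-1,4-dien-3-one F1, which already contains bonds C1–C2 and C5–C4.
 - Nitromethane with t-BuOK in t-BuOH–THF at 60 °C then supplies C3 by two addition–elimination events. This benzannulation is related to the conversion of 4-pyranones into 4-nitrophenols with nitromethane.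
 - Acidification comes back to the route at 11.

2. Step 8. The acidic nitrosating medium may C-nitrosate or oxidise the methoxy-rich rings A and B. The aryl radical may also abstract hydrogen in the mixed organic–aqueous medium, so that the nitrogen function is lost without gain of oxygen.
 - The fallback sets out from 17 and makes the C–O bond through boron.
 - t-BuONO and B2pin2 in MeCN at rt effect an acid-free, copper-free Sandmeyer-type borylation in which no diazonium salt accumulates. This should give 2-[3,5-bis(ArO)-4-(3,4,5-trimethoxyphenoxy)phenyl]-4,4,5,5-tetramethyl-1,3,2-dioxaborolane F2.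
 - Oxidation with 30% H2O2 and aqueous NaOH in THF at 0 °C comes back to the route at 19.

3. Step 9. The cleavage may stall when partly cleaved boron aryloxides precipitate. The free polyphenol, especially the pyrogallol-type ring E, may also be oxidised by air during isolation.
 - The fallback sets out from 19 and follows a derivatise–purify–release sequence.
 - After BBr3 treatment (1,2-dichloroethane, 50 °C) and aqueous quench, the crude material is not purified. It is peracetylated directly (Ac2O, pyridine, cat. DMAP, rt) to the hexadecaacetate of the target F3.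
 - F3 is neutral and air-stable, so it can be chromatographed on silica and separated from under-cleaved material, which is resubmitted to BBr3.
 - Deacetylation with degassed K2CO3 in MeOH–THF at 0 °C under Ar, followed by cold dilute aqueous HCl and extraction, comes back to the route at 20.

Further compounds
F1 | step 4 | (1Z,4Z)-1,5-bis(dimethylamino)-2,4-bis(ArO)penta-1,4-dien-3-one | CN(C)/C=C(Oc1c(OC)cc(OC)c(-c2c(OC)cc(OC)cc2OC)c1OC)/C(=O)/C(Oc1c(OC)cc(OC)c(-c2c(OC)cc(OC)cc2OC)c1OC)=C/N(C)C
F2 | step 8 | 2-[3,5-bis(ArO)-4-(3,4,5-trimethoxyphenoxy)phenyl]-4,4,5,5-tetramethyl-1,3,2-dioxaborolane | CC1(C)OB(OC1(C)C)c1cc(Oc2c(OC)cc(OC)c(-c3c(OC)cc(OC)cc3OC)c2OC)c(Oc2cc(OC)c(OC)c(OC)c2)c(Oc2c(OC)cc(OC)c(-c3c(OC)cc(OC)cc3OC)c2OC)c1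
F3 | step 9 | hexadecaacetate of the target | CC(=O)Oc1cc(OC(C)=O)c(-c2c(OC(C)=O)cc(OC(C)=O)c(Oc3cc(OC(C)=O)cc(Oc4c(OC(C)=O)cc(OC(C)=O)c(-c5c(OC(C)=O)cc(OC(C)=O)cc5OC(C)=O)c4OC(C)=O)c3Oc3cc(OC(C)=O)c(OC(C)=O)c(OC(C)=O)c3)c2OC(C)=O)c(OC(C)=O)c1
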